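A falling L peak is easily read as L turned into J, but L can also leave by pairing with Q as G, and that counts as reacted here. So the loss of L is best reckoned whole.

in all of them: L 0.40 M

| charge | E | remark | time |
|---|---|---|---|
| ochre | 0.31 M | run made earlier |  |
| red | 0.52 M | run made earlier |  |
| east | 0.780 M |  | 8.0 min |
| south-west | 0.600 M |  | 8.0 min |

| run | time / min | L / % | D / % |
|---|---|---|---|
| ochre | 2.00 | 90.2 | 0 |
| ochre | 4.00 | 81.8 | 0 |
| ochre | 6.00 | 74.1 | 0 |
| ochre | 8.00 | 68.5 | 0.3 |
| red | 0.667 | 94.5 | 0.8 |
| red | 1.33 | 88.4 | 0 |
| red | 3.00 | 77.0 | 0 |
| red | 8.00 | 52.0 | 0 |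

(scatter of a reading: 0.3 percentage points)

- part of the L that has reacted at the end, east
- part of the L that has reacted at the end, south-west
- what raising the concentration of E from its lowest to its highest value here does to the part of the L that has reacted (changes below 5 percentage points count as none) (no change / it rises / it falls)

- amounts and yields of Q count G too
- the analysis behind the earlier runs scatters by 0.3 percentage points, standard deviation
- candidate steps: E + J -> D + Q; L + Q <-> G; J -> X; L + E -> J + Q
- what has gone from L into another species counts as reacted, even if it can come back

At 8.00 min, the time asked, take the natural logarithm of L charged over L left and divide it by [E] as charged times the time. Ochre gives 0.153 L mol⁻¹ min⁻¹ and red 0.157 L mol⁻¹ min⁻¹. They lie within 3.04% of each other, although [E] differs by a factor 1.68. Their mean is 0.155 L mol⁻¹ min⁻¹.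

The carried number is the exposure N, this mean times [E] as charged times the time, in the manner of a pseudo-first-order reckoning: east has 0.966 and south-west 0.743. Free L is then exp(−N) of its charge, and the rest has reacted: 62.0% in east, 52.5% in south-west. That is a rise of 9.5 percentage points, beyond the 5 points that counts.

Was one number enough? Across [E] at this time, ochre and red say yes. Across time, no: ochre at 2.00 min gives 0.166 L mol⁻¹ min⁻¹, higher than at its end. A later reading should therefore fall below this reckoning.

The forecast says 63.5% for east and 53.5% for south-west, both above this reckoning, and that it rises, counting in “L tied up as G with Q”.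

The flask gives 62.1% in east and 52.7% in south-west. For the reacted part of L, as [E] goes from its south-west value to its east value: it rises, a change of 9.4 points.

    E + J → D + Q (k = 3.70 × 10⁻⁵ L mol⁻¹ s⁻¹)
    L + Q ⇌ G, settled at all times (K = 78.0 L mol⁻¹)
    J → X (k = 8.20 × 10⁻⁴ s⁻¹)
    L + E → J + Q (k = 0.00150 L mol⁻¹ s⁻¹)

With nothing binding Q, south-west reaches 31.7%, less than the 52.7% it has. East's exposure of 0.966 leaves 38.1% of L free, and the flask holds 38%.

East read at 15 min has N of 1.81, which gives 83.7% reacted. The flask gives 80.4%, below that figure.

The readings are simulated from invented constants; scatter was added.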